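# Proposed synthesis of (3S,4S,3'S,4'S)-7,8-didehydro-β,β-carotene-3,4,3',4'-tetrol (29)

## Analysis of the target

Target 29 is a C40 carotenoid: two 2,6,6-trimethylcyclohexene rings (ring A, C1–C6; ring B, C1'–C6') are joined through C6 and C6' by a linear C22 chain with methyl groups on C9, C13, C13' and C9'. Ring A is attached through the C7≡C8 triple bond and ring B through the E double bond C7'=C8'. The eight chain double bonds from C9=C10 to C7'=C8' are all E and, with the two ring double bonds C5=C6 and C5'=C6', form one conjugated chromophore. There are four stereocentres, C3, C4, C3' and C4', all S, and in each ring the two hydroxyl groups are trans. The two pairs are too far apart to influence each other, so each ring must receive its configuration independently, best from one enantiopure building block. The polyene is sensitive to light, oxygen, heat and acid. The C4 and C4' hydroxyl groups are allylic and, once the chain is in place, ionise easily under acid, so late steps should be neutral or basic and a late deprotection is unwelcome. The main difficulty is that the halves are almost, but not quite, identical: a dimerising synthesis is excluded, yet the ends differ at one position only. The strategy rests on this feature: from C9 to C9' the chain is constitutionally symmetric and the termini differ only at C7–C8. The ethynyl ring diol 4 can therefore serve as ring A directly (C7≡C8) and, after syn hydrometalation and iodination to the dienyl iodide 8, as ring B (C7'=C8').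

## Retrosynthetic reasoning

**C8–C9 and C8'–C9'.** Target 29 is cut at the two bonds that link the methyl-bearing carbons C9 and C9' to C8 and C8'. This gives alkyne 4, dienyl iodide 8 and the C18 heptaene 26, which carries iodine on C9 and, on C9', boron held in the cage derived from 15. The cut is made here because these are the only bonds whose cleavage leaves a symmetric chain skeleton and two ring pieces of one origin. A cut further into the chain would give two different ring-bearing polyenes, each to be built separately. The forward reaction must join the sp carbon C8 to C9 while boron stays silent, then release boron and join C9' to C8' without disturbing seven double bonds. Both events are stereoretentive cross-couplings that tolerate free hydroxyl groups, so 29 forms without a protecting group.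

**C8'–I.** Iodide 8 is traced to alkyne 4 by syn hydrometalation, with the metal on the terminal carbon, and iodination with retention, which fixes the E geometry of C7'=C8'. The hydroxyl groups would consume the metal hydride, so they are silylated for these operations (5, 7) and freed again before the coupling. The gain is that the four stereocentres are set once, in one compound.

**C4–O, the oxirane and C7–C8.** The trans diol of 4 comes from oxirane 3 by anti opening at the allylic carbon C4, and 3 from dienyne 2 by enantioselective oxygen transfer to C3=C4, the only cis-disubstituted double bond. Dienyne 2 comes from safranal 1 by one-carbon homologation of the aldehyde. The forward sequence must distinguish C3=C4 from the tetrasubstituted C5=C6 and open the oxirane at C4 with inversion. The regiochemistry of the opening matters for enantiomeric purity: opening at C3 would give the enantiomeric trans diol.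

**C11=C12 and C11'=C12'.** Heptaene 26 is cut at its two disubstituted double bonds by Horner–Wadsworth–Emmons disconnections. The central piece is the C10 bis(phosphonate) 24 and the ends are the two C4 aldehydes 13 (iodine on C9) and 20 (caged boron on C9'). The polarity is chosen so that boron sits on the aldehyde partner. A phosphonate on the boron fragment would need a strong base in the presence of the cage's acidic CH2 groups. The order is 13 first (to 25), then 20, so the cage meets only the stabilised carbanion of 25. The trisubstituted double bonds C13=C14 and C13'=C14' are carried in from 24 and those at C9 and C9' from the C4 pieces.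

**The C10 unit.** Bis(phosphonate) 24 comes from dibromide 23, diol 22 and the dialdehyde 21 by reduction, bromination and Arbuzov reaction.

**The C4 units.** Aldehydes 13 and 20 both derive from the E iodo alcohol 12, made from butynol 9 by syn hydrometalation (metal on C3) and iodination. Oxidation of 12 gives 13. Silylation (14), iodine–lithium exchange, borylation and complexation with 15 (18), desilylation (19) and oxidation give 20. One hydrometalation thus sets the geometry of both C9=C10 and C9'=C10'.

## Alternatives that were turned down

**Alternative 1:** This plan is organised around the ring stereocentres. The disconnection is at the C3–O and C4–O bonds: the diol is traced to oxirane A2 and this to the trimethylsilyl-capped dienyne A1. In the forward key step, the oxo species from the chloride of trivalent manganese with N,N'-bis(3,5-di-tert-butylsalicylidene)cyclohexane-1,2-diamine and NaOCl transfers oxygen to C3=C4 of A1 and closes the oxirane of A2. Anti opening at C4 then gives the trans diol.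
- For it: both stereocentres come from an achiral diene in one catalytic step, a cis-disubstituted alkene conjugated to a π system is the best substrate class for this catalyst, and the silyl cap keeps hypochlorite away from the alkyne C–H.
- Against it: it is a plan for ring A only. It does not say how forty carbons are joined or how the C7–C8 end is told from the C7'–C8' end, and the cap costs two extra steps.
- Comparison: on the stereocentres it is as strong as the chosen route, which uses the same kind of oxygen transfer in step 2 (on the uncapped dienyne 2, with a peracid as oxidant). What the chosen strategy adds is the solution for the chain: one ring unit for both ends and the last two skeletal bonds made in one operation that delivers unprotected 29.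

**Alternative 2:** The disconnection is at the C7≡C8 triple bond and the C6–C7 bond. Enyne A4 is traced to the cross-conjugated ketone A3, whose carbonyl carbon is C8. In the forward key step LiC(N2)SiMe3 adds to the carbonyl of A3, Me3SiOLi and N2 are lost, and the alkylidene carbene at the new carbon C7 rearranges by 1,2-shift of an alkenyl group to A4.
- For it: the triple bond is made without a transition metal, the C9=C10 geometry is fixed before the rearrangement, and both groups on the carbene are alkenyl, so either shift gives the same alkyne.
- Against it: the carbonyl of A3 lies between the ring carbon C6, flanked by the C1 gem-dimethyl group and the C5 methyl group, and an α-methylalkenyl group, so addition of a bulky nucleophile will be slow and vinylogous deprotonation can compete. The carbene can also insert into the nearby methyl C–H bonds. A4 covers only C1–C11 of ring A with three protecting groups, so a long linear chain extension, a separate ring B synthesis and a late deprotection would follow.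
- Comparison: the chosen route uses the same type of rearrangement in its easiest form (hydrogen shift from aldehyde 1, step 1) and then forms C8–C9 by alkynylation. The alternative avoids palladium at C8–C9; the chosen strategy offers convergence and no protecting group at the C40 stage instead.

**Alternative 3:** The disconnection is at the C9–CH3 and C10–C11 bonds. In the forward key step AlMe3 with Cp2ZrCl2 adds methyl to C9 and aluminium to C10 of the terminal alkyne of diyne A5, and the alkenylalane couples with the C11 iodide A6 under Pd(PPh3)4 and ZnCl2 to give the tetrasilyl ether A7.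
- For it: syn carbometalation builds the C9=C10 double bond with very high geometric fidelity. On this point it is stronger than any olefination and equal to the chosen route, where the same bond comes from a syn hydrometalation (step 7). It is also convergent and forms two C–C bonds in one flask.
- Against it: AlMe3 forces protection of all four hydroxyl groups, so the coupling product is A7 and a fourfold desilylation must be run on the C40 polyene, with allylic silyl ethers at C4 and C4'. A5 needs a conjugated diyne whose internal triple bond may also be carbometalated. A6 is a C26 heptaenyl iodide carrying ring B that needs its own long linear synthesis. The two ring units are unrelated, so the symmetry of the chain is not used.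
- Comparison: the chosen strategy gives up building C9=C10 in the key step. In exchange it offers free hydroxyl groups throughout the endgame, one ring intermediate for both ends, and a chain piece (26) made from one C10 and two C4 units.

Key step: step 18

Assumption: the (R,R) manganese salen catalyst is taken to give the (3S,4R)-oxirane 3, by analogy with indene and 1,2-dihydronaphthalene, where the (S,S) catalyst gives the S configuration at the oxirane carbon next to the unsaturated substituent; if the sense is reversed, the (S,S) catalyst is used and nothing else changes.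

## Route

Step 1
Reactants: 1 safranal (2,6,6-trimethylcyclohexa-1,3-diene-1-carbaldehyde)
Product: 2 1-ethynyl-2,6,6-trimethylcyclohexa-1,3-diene
Conditions: Me3SiCHN2, LiN(i-Pr)2, THF, −78 °C; then 1, −78 °C → rt
Reagents that add atoms: trimethylsilyldiazomethane, C[Si](C)(C)C=[N+]=[N-]
Why: Colvin rearrangement: the lithiated diazomethane adds to the aldehyde, Me3SiOLi and N2 are lost, and the alkylidene carbene gives the terminal alkyne by 1,2-hydrogen shift. The aldehyde has no α-hydrogen and addition at −78 °C should outrun vinylogous deprotonation.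

Step 2
Reactants: 2 1-ethynyl-2,6,6-trimethylcyclohexa-1,3-diene
Product: 3 (1R,6S)-3-ethynyl-2,4,4-trimethyl-7-oxabicyclo[4.1.0]hept-2-ene (the 3S,4R oxirane in carotenoid numbering)
Conditions: (R,R)-[N,N'-bis(3,5-di-tert-butylsalicylidene)cyclohexane-1,2-diaminato]MnCl (5 mol %), mCPBA, NMO, CH2Cl2, −78 °C
Reagents that add atoms: mCPBA, O=C(OO)c1cccc(Cl)c1
Why: Manganese salen (Jacobsen–Katsuki) epoxidation of a cis-disubstituted alkene conjugated to a π system, the preferred substrate class; the tetrasubstituted C5=C6 bond and the alkyne are not attacked at −78 °C. The catalyst selects the face of C3=C4 and so sets C3 (S) and C4 (R) together, and the ring enforces the cis oxirane.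

Step 3
Reactants: 3 (1R,6S)-3-ethynyl-2,4,4-trimethyl-7-oxabicyclo[4.1.0]hept-2-ene
Product: 4 (1S,2S)-4-ethynyl-3,5,5-trimethylcyclohex-3-ene-1,2-diol
Conditions: HClO4 (cat.), THF–H2O, 0 °C
Reagents that add atoms: water, O
Why: Acid-catalysed hydrolysis of a vinyl oxirane: the protonated oxirane opens at the allylic C4–O bond, which the C5=C6–C≡C system weakens, and water enters anti to the leaving oxygen. C3 keeps its configuration (S) and C4 is inverted (R to S), which gives the trans diol. Attack at C6 is blocked by the quaternary C1, and dilute acid at low temperature keeps the opening close to SN2.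

Step 4
Reactants: 4 (1S,2S)-4-ethynyl-3,5,5-trimethylcyclohex-3-ene-1,2-diol
Product: 5 bis(triethylsilyl) ether of 4, {[(1S,2S)-4-ethynyl-3,5,5-trimethylcyclohex-3-ene-1,2-diyl]bis(oxy)}bis(triethylsilane)
Conditions: Et3SiCl, imidazole, DMAP (cat.), DMF, 0 °C → rt
Reagents that add atoms: chlorotriethylsilane, CC[Si](Cl)(CC)CC
Why: Standard silylation of two secondary alcohols; the triethylsilyl group is small enough for the hindered C4 hydroxyl and is inert to the zirconium hydride and iodine of step 5.

Step 5
Reactants: 5 bis(triethylsilyl) ether of 4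
Product: 7 {[(1S,2S)-4-[(E)-2-iodoethenyl]-3,5,5-trimethylcyclohex-3-ene-1,2-diyl]bis(oxy)}bis(triethylsilane), via alkenylzirconocene chloride 6 (not isolated)
Conditions: Cp2Zr(H)Cl, THF, rt, dark; then I2, 0 °C
Reagents that add atoms: iodine, II (Cp2Zr(H)Cl, Cl[ZrH](C1C=CC=C1)C1C=CC=C1, puts zirconium into intermediate 6 and only hydrogen into 7)
Why: Hydrozirconation–iodination of a terminal alkyne: syn addition places zirconium on the terminal carbon C8 for steric reasons, and iodine cleaves the C–Zr bond with retention, which gives the E iodide.

Step 6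
Reactants: 7 bis(triethylsilyl) ether of the dienyl iodide
Product: 8 (1S,2S)-4-[(E)-2-iodoethenyl]-3,5,5-trimethylcyclohex-3-ene-1,2-diol
Conditions: Bu4NF, AcOH, THF, 0 °C, dark
Reagents that add atoms: none
Why: Fluoride-mediated desilylation; acetic acid buffers the medium so that the alkenyl iodide does not meet free alkoxide, and no acid strong enough to ionise the allylic C4–O bond is present.

Step 7
Reactants: 9 but-2-yn-1-ol
Product: 12 (2E)-3-iodobut-2-en-1-ol, via aluminium alkoxide 10 (not isolated), via alkenylzirconocene chloride 11 (not isolated)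
Conditions: i-Bu2AlH (1 equiv), THF, 0 °C; Cp2Zr(H)Cl, rt; then I2, −78 → 0 °C; aq. HCl work-up
Reagents that add atoms: iodine, II (i-Bu2AlH, CC(C)C[AlH]CC(C)C, and Cp2Zr(H)Cl, Cl[ZrH](C1C=CC=C1)C1C=CC=C1, put atoms only into intermediates 10 and 11)
Why: Hydrozirconation–iodination of an internal alkynol whose hydroxyl is first masked as the aluminium alkoxide so that it does not consume the zirconium hydride. Syn addition and equilibration with a slight excess of hydride should place zirconium on C3, away from the bulky CH2OAl group. Iodination with retention then leaves iodine trans to CH2OH (E).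

Step 8
Reactants: 12 (2E)-3-iodobut-2-en-1-ol
Product: 13 (2E)-3-iodobut-2-enal
Conditions: MnO2, CH2Cl2, rt, dark
Reagents that add atoms: none
Why: Allylic oxidation with MnO2 is neutral and stops at the aldehyde; the light-sensitive product is used at once to avoid E/Z drift.

Step 9
Reactants: 12 (2E)-3-iodobut-2-en-1-ol
Product: 14 tert-butyl{[(2E)-3-iodobut-2-en-1-yl]oxy}dimethylsilane
Conditions: t-BuMe2SiCl, imidazole, CH2Cl2, 0 °C → rt
Reagents that add atoms: tert-butyldimethylsilyl chloride, CC(C)(C)[Si](C)(C)Cl
Why: Silylation of a primary allylic alcohol, needed so that the iodine–lithium exchange of step 10 meets no acidic hydrogen.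

Step 10
Reactants: 14 tert-butyl{[(2E)-3-iodobut-2-en-1-yl]oxy}dimethylsilane; 15 N-methyliminodiacetic acid
Product: 18 2-[(2Z)-4-{[tert-butyl(dimethyl)silyl]oxy}but-2-en-2-yl]-6-methyl-1,3,6,2-dioxazaborocane-4,8-dione, via alkenyllithium 16 (not isolated), via lithium triisopropoxyborate 17 (not isolated)
Conditions: t-BuLi (2 equiv), Et2O, −78 °C; B(Oi-Pr)3, −78 °C → rt; then 15, DMSO, 110 °C
Reagents that add atoms: triisopropyl borate, CC(C)OB(OC(C)C)OC(C)C (tert-butyllithium, [Li]C(C)(C)C, puts lithium into intermediates 16 and 17 only)
Why: Iodine–lithium exchange gives a configurationally stable alkenyllithium, which is trapped as the borate, and transligation with the diacid 15 gives the air-stable cage. Boron stays trans to the CH2O carbon; the descriptor is Z only because methyl outranks boron. If the silyl ether is lost in hot DMSO, alcohol 19 results directly.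

Step 11
Reactants: 18 silyl ether of the C4 boronate
Product: 19 2-[(2Z)-4-hydroxybut-2-en-2-yl]-6-methyl-1,3,6,2-dioxazaborocane-4,8-dione
Conditions: HF·pyridine, THF, 0 °C → rt
Reagents that add atoms: none
Why: Acidic fluoride removes the silyl group; the iminodiacetate cage tolerates HF·pyridine, whereas basic fluoride sources would open it.

Step 12
Reactants: 19 2-[(2Z)-4-hydroxybut-2-en-2-yl]-6-methyl-1,3,6,2-dioxazaborocane-4,8-dione
Product: 20 (2Z)-3-(6-methyl-4,8-dioxo-1,3,6,2-dioxazaborocan-2-yl)but-2-enal
Conditions: Dess–Martin periodinane, CH2Cl2–MeCN, rt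
Reagents that add atoms: none
Why: Dess–Martin oxidation of the allylic alcohol under neutral, non-aqueous conditions, which the cage is known to survive; the tetracoordinate boron does not react with the oxidant.

Step 13
Reactants: 21 (2E,4E,6E)-2,7-dimethylocta-2,4,6-trienedial
Product: 22 (2E,4E,6E)-2,7-dimethylocta-2,4,6-triene-1,8-diol
Conditions: NaBH4, MeOH–THF, 0 °C
Reagents that add atoms: none
Why: 1,2-Reduction of both conjugated aldehydes by NaBH4; the triene geometry is untouched.

Step 14
Reactants: 22 (2E,4E,6E)-2,7-dimethylocta-2,4,6-triene-1,8-diol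
Product: 23 (2E,4E,6E)-1,8-dibromo-2,7-dimethylocta-2,4,6-triene
Conditions: PBr3, pyridine (cat.), Et2O, −10 °C, dark
Reagents that add atoms: phosphorus tribromide, BrP(Br)Br
Why: Conversion of primary allylic alcohols into bromides with PBr3 at low temperature; the sensitive dibromide is used crude.

Step 15
Reactants: 23 (2E,4E,6E)-1,8-dibromo-2,7-dimethylocta-2,4,6-triene
Product: 24 tetraethyl [(2E,4E,6E)-2,7-dimethylocta-2,4,6-triene-1,8-diyl]bis(phosphonate)
Conditions: P(OEt)3, toluene, 110 °C
Reagents that add atoms: triethyl phosphite, CCOP(OCC)OCC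
Why: Michaelis–Arbuzov reaction at two primary allylic bromides; direct SN2 attack of phosphorus keeps the E trisubstituted double bonds in place.

Step 16
Reactants: 24 tetraethyl [(2E,4E,6E)-2,7-dimethylocta-2,4,6-triene-1,8-diyl]bis(phosphonate); 13 (2E)-3-iodobut-2-enal
Product: 25 diethyl [(2E,4E,6E,8E,10E)-11-iodo-2,7-dimethyldodeca-2,4,6,8,10-pentaen-1-yl]phosphonate
Conditions: 24 (excess), NaN(SiMe3)2 (1 equiv per 13), THF, −78 °C; then 13, −78 → 0 °C, dark
Reagents that add atoms: none
Why: Horner–Wadsworth–Emmons olefination that forms C11=C12 with E selectivity. Using 24 in excess with one equivalent of base gives mainly the monoanion, which adds to the aldehyde at −78 °C before any 25 exists to be deprotonated, so the second phosphonate should survive. 1,2-Addition to the aldehyde should be faster than attack at the iodine-bearing carbon.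

Step 17
Reactants: 25 diethyl [(2E,4E,6E,8E,10E)-11-iodo-2,7-dimethyldodeca-2,4,6,8,10-pentaen-1-yl]phosphonate; 20 (2Z)-3-(6-methyl-4,8-dioxo-1,3,6,2-dioxazaborocan-2-yl)but-2-enal
Product: 26 2-[(2Z,4E,6E,8E,10E,12E,14E)-15-iodo-6,11-dimethylhexadeca-2,4,6,8,10,12,14-heptaen-2-yl]-6-methyl-1,3,6,2-dioxazaborocane-4,8-dione
Conditions: 25 (1.1 equiv), NaN(SiMe3)2 (1.0 equiv), THF, −78 °C; then 20 in THF–DMF, −78 → 0 °C, dark
Reagents that add atoms: none
Why: Horner–Wadsworth–Emmons olefination that forms C11'=C12' (E). The base is used up by the phosphonate before 20 is added, so the cage meets only a stabilised carbanion, a situation formyl-substituted iminodiacetate boronates are known to tolerate. The product can be purified on silica and crystallised, which also removes minor Z isomers.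

Step 18
Reactants: 4 (1S,2S)-4-ethynyl-3,5,5-trimethylcyclohex-3-ene-1,2-diol; 26 C18 heptaenyl iodide iminodiacetate boronate; 8 (1S,2S)-4-[(E)-2-iodoethenyl]-3,5,5-trimethylcyclohex-3-ene-1,2-diol
Product: 29 (3S,4S,3'S,4'S)-7,8-didehydro-β,β-carotene-3,4,3',4'-tetrol (target), via C27 enyne iminodiacetate boronate 27 (not isolated), via C27 enyne boronic acid 28 (not isolated)
Conditions: 4 (limiting), 26, Pd(PPh3)4 (5 mol %), CuI (10 mol %), Et3N, THF, rt, degassed, dark; then 8, 3 M aq. NaOH, Pd(PPh3)4 (5 mol %), rt → 40 °C
Reagents that add atoms: none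
Why: Zerovalent palladium inserts into the C9–I bond of 26, the copper acetylide of 4 (CuI, Et3N) transmetalates, and reductive elimination forms C8–C9 to give 27; the boron of 26 is tetracoordinate, has no vacant orbital and cannot transmetalate, so the chain does not oligomerise. Aqueous NaOH then cleaves the cage to boronic acid 28, whose hydroxide-activated boron transmetalates to the divalent alkenylpalladium iodide formed by oxidative addition into the C8'–I bond of 8, and reductive elimination forms C8'–C9'. The closest known reaction type is iterative cross-coupling of haloalkenyl iminodiacetate boronates, a Sonogashira coupling followed by a Suzuki–Miyaura coupling with release of boron in the flask. No ring is closed and no stereocentre is made; the four carbinol centres are spectators. The step needs chemoselectivity between the two chain termini, which the mask on boron secures until hydroxide is added. It also needs selectivity between the two iodides, secured by adding 8 only after the limiting alkyne 4 is consumed, so that no alkyne is left to couple with 8. Alkene geometry is retained because oxidative addition, transmetalation and reductive elimination at sp2 carbon are all stereoretentive, and the free hydroxyl groups interfere with neither coupling. Crystallisation in the dark should give all-E 29.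

## Compound list

1 | safranal, 2,6,6-trimethylcyclohexa-1,3-diene-1-carbaldehyde | CC1=C(C=O)C(C)(C)CC=C1 | starting material
2 | 1-ethynyl-2,6,6-trimethylcyclohexa-1,3-diene | CC1=C(C#C)C(C)(C)CC=C1 | intermediate
3 | (1R,6S)-3-ethynyl-2,4,4-trimethyl-7-oxabicyclo[4.1.0]hept-2-ene | CC1=C(C#C)C(C)(C)C[C@@H]2O[C@H]12 | intermediate
4 | (1S,2S)-4-ethynyl-3,5,5-trimethylcyclohex-3-ene-1,2-diol | CC1=C(C#C)C(C)(C)C[C@H](O)[C@H]1O | intermediate
5 | {[(1S,2S)-4-ethynyl-3,5,5-trimethylcyclohex-3-ene-1,2-diyl]bis(oxy)}bis(triethylsilane) | CC1=C(C#C)C(C)(C)C[C@H](O[Si](CC)(CC)CC)[C@H]1O[Si](CC)(CC)CC | intermediate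
6 | chloro(bis-cyclopentadienyl)zirconium (E)-alkenyl derivative of 5, zirconium on C8 | CC1=C(/C=C/[Zr](Cl)(C2C=CC=C2)C2C=CC=C2)C(C)(C)C[C@H](O[Si](CC)(CC)CC)[C@H]1O[Si](CC)(CC)CC | intermediate
7 | {[(1S,2S)-4-[(E)-2-iodoethenyl]-3,5,5-trimethylcyclohex-3-ene-1,2-diyl]bis(oxy)}bis(triethylsilane) | CC1=C(/C=C/I)C(C)(C)C[C@H](O[Si](CC)(CC)CC)[C@H]1O[Si](CC)(CC)CC | intermediate
8 | (1S,2S)-4-[(E)-2-iodoethenyl]-3,5,5-trimethylcyclohex-3-ene-1,2-diol | CC1=C(/C=C/I)C(C)(C)C[C@H](O)[C@H]1O | intermediate
9 | but-2-yn-1-ol | CC#CCO | starting material
10 | (but-2-yn-1-yloxy)bis(2-methylpropyl)aluminium | CC#CCO[Al](CC(C)C)CC(C)C | intermediate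
11 | chloro(bis-cyclopentadienyl)zirconium (E)-alkenyl derivative of 10, zirconium on C3 | Cl[Zr](C1C=CC=C1)(C1C=CC=C1)/C(C)=C/CO[Al](CC(C)C)CC(C)C | intermediate
12 | (2E)-3-iodobut-2-en-1-ol | I/C(C)=C/CO | intermediate
13 | (2E)-3-iodobut-2-enal | I/C(C)=C/C=O | intermediate
14 | tert-butyl{[(2E)-3-iodobut-2-en-1-yl]oxy}dimethylsilane | I/C(C)=C/CO[Si](C)(C)C(C)(C)C | intermediate
15 | N-methyliminodiacetic acid | CN(CC(=O)O)CC(=O)O | starting material
16 | [(2Z)-4-{[tert-butyl(dimethyl)silyl]oxy}but-2-en-2-yl]lithium | [Li]/C(C)=C/CO[Si](C)(C)C(C)(C)C | intermediate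
17 | lithium [(2Z)-4-{[tert-butyl(dimethyl)silyl]oxy}but-2-en-2-yl]tri(propan-2-yloxy)borate | [Li+].CC(C)O[B-](OC(C)C)(OC(C)C)/C(C)=C/CO[Si](C)(C)C(C)(C)C | intermediate
18 | 2-[(2Z)-4-{[tert-butyl(dimethyl)silyl]oxy}but-2-en-2-yl]-6-methyl-1,3,6,2-dioxazaborocane-4,8-dione | CC(C)(C)[Si](C)(C)OC/C=C(C)/B1OC(=O)CN(C)CC(=O)O1 | intermediate
19 | 2-[(2Z)-4-hydroxybut-2-en-2-yl]-6-methyl-1,3,6,2-dioxazaborocane-4,8-dione | OC/C=C(C)/B1OC(=O)CN(C)CC(=O)O1 | intermediate
20 | (2Z)-3-(6-methyl-4,8-dioxo-1,3,6,2-dioxazaborocan-2-yl)but-2-enal | O=C/C=C(C)/B1OC(=O)CN(C)CC(=O)O1 | intermediate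
21 | (2E,4E,6E)-2,7-dimethylocta-2,4,6-trienedial | O=C/C(C)=C/C=C/C=C(C)/C=O | starting material
22 | (2E,4E,6E)-2,7-dimethylocta-2,4,6-triene-1,8-diol | OC/C(C)=C/C=C/C=C(C)/CO | intermediate
23 | (2E,4E,6E)-1,8-dibromo-2,7-dimethylocta-2,4,6-triene | BrC/C(C)=C/C=C/C=C(C)/CBr | intermediate
24 | tetraethyl [(2E,4E,6E)-2,7-dimethylocta-2,4,6-triene-1,8-diyl]bis(phosphonate) | CCOP(=O)(OCC)C/C(C)=C/C=C/C=C(C)/CP(=O)(OCC)OCC | intermediate
25 | diethyl [(2E,4E,6E,8E,10E)-11-iodo-2,7-dimethyldodeca-2,4,6,8,10-pentaen-1-yl]phosphonate | CCOP(=O)(OCC)C/C(C)=C/C=C/C=C(C)/C=C/C=C(C)/I | intermediate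
26 | 2-[(2Z,4E,6E,8E,10E,12E,14E)-15-iodo-6,11-dimethylhexadeca-2,4,6,8,10,12,14-heptaen-2-yl]-6-methyl-1,3,6,2-dioxazaborocane-4,8-dione (C9 to C9' chain, iodine on C9, boron on C9') | I/C(C)=C/C=C/C(C)=C/C=C/C=C(C)/C=C/C=C(C)/B1OC(=O)CN(C)CC(=O)O1 | intermediate
27 | iminodiacetate boronate of the ring A C27 enyne (26 with iodine replaced by the ethynyl carbon C8 of 4) | CC1=C(C#C/C(C)=C/C=C/C(C)=C/C=C/C=C(C)/C=C/C=C(C)/B2OC(=O)CN(C)CC(=O)O2)C(C)(C)C[C@H](O)[C@H]1O | intermediate
28 | boronic acid of the ring A C27 enyne (27 with the cage hydrolysed) | CC1=C(C#C/C(C)=C/C=C/C(C)=C/C=C/C=C(C)/C=C/C=C(C)/B(O)O)C(C)(C)C[C@H](O)[C@H]1O | intermediate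
29 | (3S,4S,3'S,4'S)-7,8-didehydro-β,β-carotene-3,4,3',4'-tetrol | CC1=C(C#C/C(C)=C/C=C/C(C)=C/C=C/C=C(C)/C=C/C=C(C)/C=C/C2=C(C)[C@H](O)[C@@H](O)CC2(C)C)C(C)(C)C[C@H](O)[C@H]1O | target

## Step count and least certain steps

Total step count: 18. Longest linear sequence: 7 steps (1 → 2 → 3 → 4 → 5 → 7 → 8 → 29, and equally 9 → 12 → 14 → 18 → 19 → 20 → 26 → 29).

**Step 18 (key step).** The most likely failure is loss of the boronic acid once hydroxide is added while copper salts are still present, by protodeboronation or oxidative homocoupling of the heptaenylboron species. Partial coupling of residual alkyne with 8 and E/Z scrambling under prolonged exposure to palladium are further risks. The fallback closes the chain by olefination instead of cross-coupling. It sets out from 4, 8, 13, 20 and 24 and comes back to the route at 29.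
- Sonogashira coupling of 4 with 13 (Pd(PPh3)4, CuI, Et3N) should give the ring A ynenal F1.
- Slow hydrolysis of 20 with aqueous K3PO4 releases the boronic acid F2, which couples with 8 (Pd(OAc)2, dicyclohexyl(2',6'-dimethoxybiphenyl-2-yl)phosphine) to the ring B dienal F3.
- Olefination of the monoanion of 24 (in excess, with extra base to cover the hydroxyl groups) with F1 gives the C25 phosphonate F4.
- A second Horner–Wadsworth–Emmons reaction of F4 with F3 gives 29.

**Step 3.** Inversion at C4 may not be clean if the opening passes through a free allyl cation, which would give the cis diol. The cation, delocalised into the alkyne, may also be captured at its far end. The fallback sets out from 3 and comes back at 4: acetolysis in buffered acetic acid (AcOH, NaOAc) lets the better nucleophile acetate open the oxirane at C4 with inversion to the trans hydroxy acetate F5, and K2CO3 in methanol then frees 4.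

**Step 2.** Facial selectivity may be insufficient, or oxidation may spill over to the C5=C6 bond. The fallback changes from catalyst control to resolution. It sets out from 4 of insufficient enantiomeric purity and comes back at 4: esterification with (S)-2-methoxy-2-phenylacetic acid (carbodiimide, DMAP) gives the bis-ester F6, which is separated from the diastereomer formed by the (3R,4R) diol by crystallisation or chromatography, and K2CO3 in methanol returns enantiopure 4.

**Step 16.** The product phosphonate may be deprotonated and olefinated a second time, and the carbanion may attack the iodine-bearing carbon of 13 by addition–elimination. The fallback reverses the polarity so that the symmetric partner is the dialdehyde, whose second aldehyde is deactivated after the first olefination. It sets out from 12 and 21 and comes back at 25.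
- Bromination of 12 (CBr4, PPh3) gives the bromide F7, and Arbuzov reaction with triethyl phosphite gives the iodo phosphonate F8.
- Olefination of 21 (in excess) with the anion of F8 gives the iodo pentaenal F9.
- NaBH4 reduction gives the alcohol F10, PBr3 the bromide F11, and a second Arbuzov reaction gives 25.

**Step 10.** The iodine–lithium exchange may be incomplete, or the alkenylboron species may be protodeboronated during hot transligation. The fallback replaces the organolithium by palladium catalysis. It sets out from 14 and comes back at 18: Miyaura borylation (PdCl2(PPh3)2, PPh3, KOPh, bis(pinacolato)diboron, toluene, 50 °C) gives the pinacol boronate F12, NaIO4 with NH4OAc cleaves the pinacol to the boronic acid F13, and condensation with 15 in toluene–DMSO with removal of water gives 18.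

## Further compounds

F1 | step 18 | (2E)-5-[(3S,4S)-3,4-dihydroxy-2,6,6-trimethylcyclohex-1-en-1-yl]-3-methylpent-2-en-4-ynal | CC1=C(C#C/C(C)=C/C=O)C(C)(C)C[C@H](O)[C@H]1O
F2 | step 18 | [(2Z)-4-oxobut-2-en-2-yl]boronic acid | O=C/C=C(C)/B(O)O
F3 | step 18 | (2E,4E)-5-[(3S,4S)-3,4-dihydroxy-2,6,6-trimethylcyclohex-1-en-1-yl]-3-methylpenta-2,4-dienal | CC1=C(/C=C/C(C)=C/C=O)C(C)(C)C[C@H](O)[C@H]1O
F4 | step 18 | diethyl [(2E,4E,6E,8E,10E)-13-[(3S,4S)-3,4-dihydroxy-2,6,6-trimethylcyclohex-1-en-1-yl]-2,7,11-trimethyltrideca-2,4,6,8,10-pentaen-12-yn-1-yl]phosphonate | CCOP(=O)(OCC)C/C(C)=C/C=C/C=C(C)/C=C/C=C(C)/C#CC1=C(C)[C@H](O)[C@@H](O)CC1(C)C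
F5 | step 3 | (1S,6S)-3-ethynyl-6-hydroxy-2,4,4-trimethylcyclohex-2-en-1-yl acetate | CC1=C(C#C)C(C)(C)C[C@H](O)[C@H]1OC(C)=O
F6 | step 2 | (1S,2S)-4-ethynyl-3,5,5-trimethylcyclohex-3-ene-1,2-diyl bis[(2S)-2-methoxy-2-phenylacetate] | CC1=C(C#C)C(C)(C)C[C@H](OC(=O)[C@@H](OC)c2ccccc2)[C@H]1OC(=O)[C@@H](OC)c1ccccc1
F7 | step 16 | (2E)-1-bromo-3-iodobut-2-ene | BrC/C=C(C)/I
F8 | step 16 | diethyl [(2E)-3-iodobut-2-en-1-yl]phosphonate | CCOP(=O)(OCC)C/C=C(C)/I
F9 | step 16 | (2E,4E,6E,8E,10E)-11-iodo-2,7-dimethyldodeca-2,4,6,8,10-pentaenal | O=C/C(C)=C/C=C/C=C(C)/C=C/C=C(C)/I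
F10 | step 16 | (2E,4E,6E,8E,10E)-11-iodo-2,7-dimethyldodeca-2,4,6,8,10-pentaen-1-ol | OC/C(C)=C/C=C/C=C(C)/C=C/C=C(C)/I
F11 | step 16 | (2E,4E,6E,8E,10E)-1-bromo-11-iodo-2,7-dimethyldodeca-2,4,6,8,10-pentaene | BrC/C(C)=C/C=C/C=C(C)/C=C/C=C(C)/I
F12 | step 10 | tert-butyldimethyl{[(2Z)-3-(4,4,5,5-tetramethyl-1,3,2-dioxaborolan-2-yl)but-2-en-1-yl]oxy}silane | CC(C)(C)[Si](C)(C)OC/C=C(C)/B1OC(C)(C)C(C)(C)O1
F13 | step 10 | [(2Z)-4-{[tert-butyl(dimethyl)silyl]oxy}but-2-en-2-yl]boronic acid | CC(C)(C)[Si](C)(C)OC/C=C(C)/B(O)O
A1 | alternative 1 | [(2,6,6-trimethylcyclohexa-1,3-dien-1-yl)ethynyl]trimethylsilane | CC1=C(C#C[Si](C)(C)C)C(C)(C)CC=C1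
A2 | alternative 1 | trimethyl{[(1R,6S)-2,4,4-trimethyl-7-oxabicyclo[4.1.0]hept-2-en-3-yl]ethynyl}silane | CC1=C(C#C[Si](C)(C)C)C(C)(C)C[C@@H]2O[C@H]12
A3 | alternative 2 | (2E)-1-[(3S,4S)-3,4-bis{[tert-butyl(dimethyl)silyl]oxy}-2,6,6-trimethylcyclohex-1-en-1-yl]-4-[(4-methoxybenzyl)oxy]-2-methylbut-2-en-1-one | CC1=C(C(=O)/C(C)=C/COCc2ccc(OC)cc2)C(C)(C)C[C@H](O[Si](C)(C)C(C)(C)C)[C@H]1O[Si](C)(C)C(C)(C)C
A4 | alternative 2 | ring A C13 enyne, bis(tert-butyldimethylsilyl) ether, 4-methoxybenzyl ether at C11 | CC1=C(C#C/C(C)=C/COCc2ccc(OC)cc2)C(C)(C)C[C@H](O[Si](C)(C)C(C)(C)C)[C@H]1O[Si](C)(C)C(C)(C)C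
A5 | alternative 3 | ring A buta-1,3-diynyl unit, bis(tert-butyldimethylsilyl) ether | CC1=C(C#CC#C)C(C)(C)C[C@H](O[Si](C)(C)C(C)(C)C)[C@H]1O[Si](C)(C)C(C)(C)C
A6 | alternative 3 | ring B C26 heptaenyl iodide (iodine on C11), bis(tert-butyldimethylsilyl) ether | I/C=C/C(C)=C/C=C/C=C(C)/C=C/C=C(C)/C=C/C1=C(C)[C@H](O[Si](C)(C)C(C)(C)C)[C@@H](O[Si](C)(C)C(C)(C)C)CC1(C)C
A7 | alternative 3 | tetrakis(tert-butyldimethylsilyl) ether of the target | CC1=C(C#C/C(C)=C/C=C/C(C)=C/C=C/C=C(C)/C=C/C=C(C)/C=C/C2=C(C)[C@H](O[Si](C)(C)C(C)(C)C)[C@@H](O[Si](C)(C)C(C)(C)C)CC2(C)C)C(C)(C)C[C@H](O[Si](C)(C)C(C)(C)C)[C@H]1O[Si](C)(C)C(C)(C)C
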